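If I trusted the readings of the elm flask and nothing else, I could still compare two rates at one moment: how fast target came and how fast starting material went.

- elm: starting material 0.25 M; reagent 0.275 M; initiator 25 mM; temperature 70 °C; the very flask that is asked about, followed so far
- flask: starting material 0.25 M; reagent 0.275 M; initiator 25 mM; temperature 70 °C; time 12 h

elm run (percent of the starting material charged)

| time / h | target / % | starting material / % |
|---|---|---|
| 2.00 | 13.7 | 79.6 |
| 4.00 | 18.9 | 57.7 |
| 5.00 | 22.5 | 49.8 |
| 8.00 | 25.6 | 29.6 |

(scatter of a reading: 1 percentage point)

- the volume of additions can be left aside
- what was read earlier has a scatter of 1 percentage point, one standard deviation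
- the earlier runs do not show what temperature does; that part of a forecast is a guess

- amber: at 12 h raise the temperature by 15 K, then wait 6.0 h
- red: change nothing and wait 6.0 h more
- green: at 12 h add reagent, 50.0 % of the amount charged, then wait 6.0 h
- blue: at 12 h take out 90 % of the released group then present, then wait 6.0 h

* target, in percent of the starting material first charged, at 12 h
* what to do for the largest gain in target; "none" if nothing gains more than 2 percentage points (amber / red / green / blue / none)
* target present, in percent of the starting material first charged, after green
* target present, in percent of the starting material first charged, after blue

Over the last interval the elm flask gained 3.1 percentage points of target for 20 points of starting material lost. That gave s = 0.153, the marginal share, or selectivity: target gained per starting material lost. Over the first interval the share, s₀, had been 0.672, so it had drifted down, although the scatter makes s a rough reading.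

I assumed s would not rise again. Then the ceiling at 12 h was the last reading plus s times all the starting material then left, 30.1 %. The last interval gave a decay constant of 0.173 /h, which left 14.8 % at 12 h, so I tightened the ceiling to 27.9 %. For the floor, I assumed target did not fall and took the last reading less its scatter, 24.6 %. Waiting 6.0 h more should lose about 9.57 %, which at s gains 1.5 points, less than the margin.

The forecast put target at 27 %, which lay inside my bracket; its range, from 24 % to 30 %, reached below my floor and above my ceiling. It gave 27.5 % after green and 31 % after blue, and chose blue: “Removing the released group should restore selectivity and stop the loss”. By my reckoning, that rise from its 27 % asked for a share of 0.418 over the same loss, above s. The readings were silent on amber.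

    reagent + first chain carrier ⇌ target + second chain carrier (K = 1.70, k = 3.60 × 10⁶ /M/h, Ea = 35.0 kJ/mol, ΔH = −21.0 kJ/mol)
    2 second chain carrier → ended chains A (k = 3.60 × 10⁷ /M/s, Ea = 11.0 kJ/mol)
    starting material + target → side product (k = 0.950 /M/h, Ea = 72.0 kJ/mol)
    starting material + second chain carrier → released group + first chain carrier (k = 2.10 × 10⁶ /M/h, Ea = 42.0 kJ/mol)
    initiator → 2 initiating radical (k = 0.0130 /h, Ea = 109 kJ/mol)
    target ⇌ isomer of the product (K = 0.720, k = 0.100 /h, Ea = 114 kJ/mol, ΔH = −54.0 kJ/mol)
    starting material + initiating radical → capped initiator + first chain carrier (k = 2.30 × 10⁷ /M/h, Ea = 17.0 kJ/mol)
    2 first chain carrier → ended chains B (k = 3.10 × 10⁶ /M/s, Ea = 13.0 kJ/mol)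
    (constants at 70 °C)

The elm flask gave 24.8 %, inside the bracket and near its floor. The best choice was amber, with a gain of 8.9 points, while blue reached 25.2 % and green 25.3 %. Target's half-life by the side-product step, 2.9 h, is shorter than by the isomer step, 6.9 h. Applied to the 15.9 % of starting material left, s gives a ceiling of 2.4 points, and waiting gained 0.42 points.

The neighbour flask at 45 °C lost 11.4 % of its starting material, less than the elm flask lost by its first reading. So s and s₀ bracket its target between 1.74 % and 7.63 %. It held 7.97 %, just over the top, a share of 0.702.

The data stem from a simulated flask for an exercise; noise was put on by code.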